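The synthesis rests on a radical [3+2] annulation that closes the bicyclo[3.2.1]octane in one operation. In ent-kaurane numbering, C8 is alpha to the lactone carbonyl C7 and is the bridgehead shared by cyclohexane ring C and cyclopentane ring D, while C16 carries the exocyclic methylene. A C8 radical released from a selenide adds 6-endo to C14, the CH2 terminus of a 2-chloroallyl arm, and the C13 radical so formed closes 5-exo onto the C8 propargyl group, forging C8–C14 and C13–C16 together. The precursor is a spiro delta-lactone bearing ring A, made by titanocene-mediated coupling of a spiro-epoxide radical with a chiral alkoxybutenolide.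

Key step: step 17

Remarks: atom numbers are those of the ent-kaurane skeleton (ring A: C1–C5 and C10; lactone: C7(=O)–O–C20–C10–C9–C8; ring C: C8, C9, C11–C14; ring D: C8, C14, C13, C16, C15; C17 is the methylene carbon; C6 is the CH2OH carbon on C5). The dienone and the (+)-menthol-derived menthyloxybutenolide are assumed to be commercially available. PMB = 4-methoxybenzyl, TBDPS = tert-butyldiphenylsilyl, TBS = tert-butyldimethylsilyl.

Step 1
Reactants: 1 4,4-dimethylcyclohexa-2,5-dien-1-one; 2 potassium vinyltrifluoroborate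
Product: 3 (R)-5-ethenyl-4,4-dimethylcyclohex-2-en-1-one
Conditions: [RhCl(cod)]2 (3 mol %; cod = cycloocta-1,5-diene), (R)-2,2'-bis(diphenylphosphino)-1,1'-binaphthyl (7 mol %), Et3N, toluene/H2O, 80 °C
Reagents that add atoms: none
Why: Hayashi–Miyaura asymmetric 1,4-addition of the vinylrhodium species to one enantiotopic enone face of the achiral dienone sets C5 (the (R)-ligand is chosen from the facial model established for cyclohexenone), and the more hindered product enone should resist a second addition.

Step 2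
Reactants: 3 (R)-5-ethenyl-4,4-dimethylcyclohex-2-en-1-one
Product: 5 (S)-5-(hydroxymethyl)-4,4-dimethylcyclohex-2-en-1-one, via keto aldehyde 4 (not isolated)
Conditions: O3, CH2Cl2, −78 °C; PPh3, −78 °C to rt; then NaBH4, EtOH, −78 °C
Reagents that add atoms: ozone, [O-][O+]=O
Why: ozonolysis should cleave the electron-rich vinyl group in preference to the electron-poor enone, and NaBH4 at −78 °C should reduce the aldehyde but not the conjugated ketone, so C6 is unveiled with C5 untouched.

Step 3
Reactants: 5 (S)-5-(hydroxymethyl)-4,4-dimethylcyclohex-2-en-1-one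
Product: 6 (S)-5-[(tert-butyldiphenylsilyloxy)methyl]-4,4-dimethylcyclohex-2-en-1-one
Conditions: t-BuPh2SiCl, imidazole, DMF, 0 °C to rt
Reagents that add atoms: tert-butyl(chloro)diphenylsilane, CC(C)(C)[Si](Cl)(c1ccccc1)c1ccccc1
Why: standard silylation of the primary alcohol gives an ether that should survive every later step and is removed last.

Step 4
Reactants: 6 (S)-5-[(tert-butyldiphenylsilyloxy)methyl]-4,4-dimethylcyclohex-2-en-1-one; 7 N,N-dimethylmethyleneiminium iodide
Product: 8 (5S,6R)-6-[(dimethylamino)methyl]-5-[(tert-butyldiphenylsilyloxy)methyl]-4,4-dimethylcyclohex-2-en-1-one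
Conditions: LiN(i-Pr)2, THF, −78 °C; then 7, −78 to 0 °C
Reagents that add atoms: none
Why: C10 is the only enolisable carbon of the enone, so kinetic deprotonation gives the cross-conjugated enolate regiospecifically and its Mannich reaction installs C20 trans to the C5 side chain (this centre is erased in step 6).

Step 5
Reactants: 8 (5S,6R)-6-[(dimethylamino)methyl]-5-[(tert-butyldiphenylsilyloxy)methyl]-4,4-dimethylcyclohex-2-en-1-one
Product: 9 (2R,3S)-2-[(dimethylamino)methyl]-3-[(tert-butyldiphenylsilyloxy)methyl]-4,4-dimethylcyclohexan-1-one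
Conditions: H2 (1 atm), Pd/C (palladium on carbon), EtOAc, rt
Reagents that add atoms: none
Why: heterogeneous hydrogenation saturates the enone double bond, which has served to direct enolisation to C10, without touching the ketone or the silyl ether.

Step 6
Reactants: 9 (2R,3S)-2-[(dimethylamino)methyl]-3-[(tert-butyldiphenylsilyloxy)methyl]-4,4-dimethylcyclohexan-1-one
Product: 11 (R)-3-[(tert-butyldiphenylsilyloxy)methyl]-4,4-dimethyl-2-methylidenecyclohexan-1-one, via methiodide 10 (not isolated)
Conditions: MeI, Et2O, rt; then NaHCO3, CH2Cl2/H2O, rt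
Reagents that add atoms: none
Why: quaternisation of the Mannich base and mild E1cB loss of trimethylamine unveil the exocyclic enone, the weak base being chosen to avoid isomerisation of the alkene into the ring.

Step 7
Reactants: 11 (R)-3-[(tert-butyldiphenylsilyloxy)methyl]-4,4-dimethyl-2-methylidenecyclohexan-1-one
Product: 12 (1S,3R)-3-[(tert-butyldiphenylsilyloxy)methyl]-4,4-dimethyl-2-methylidenecyclohexan-1-ol
Conditions: NaBH4, CeCl3·7H2O, MeOH, −78 °C
Reagents that add atoms: none
Why: Luche 1,2-reduction should deliver hydride to the carbonyl face opposite the C5 side chain, setting the C1 hydroxyl cis to the CH2OSi group as in the target.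

Step 8
Reactants: 12 (1S,3R)-3-[(tert-butyldiphenylsilyloxy)methyl]-4,4-dimethyl-2-methylidenecyclohexan-1-ol
Product: 13 4-methoxybenzyl ether of 12
Conditions: NaH, 4-methoxybenzyl chloride, n-Bu4NI (cat.), DMF, 0 °C to rt
Reagents that add atoms: 4-methoxybenzyl chloride, COc1ccc(CCl)cc1
Why: Williamson etherification gives a C1 ether that cannot migrate or lactonise and that should tolerate the amide bases, the titanium reagent and the stannane used later.

Step 9
Reactants: 13 4-methoxybenzyl ether of 12
Product: 14 spiro-epoxide at C10–C20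
Conditions: 3-chloroperoxybenzoic acid, CH2Cl2, 0 °C
Reagents that add atoms: 3-chloroperoxybenzoic acid, OOC(=O)c1cccc(Cl)c1
Why: Prilezhaev epoxidation of the only alkene, expected mainly anti to the two flanking substituents, gives an epoxide whose C10 configuration is irrelevant because C10 becomes a planar radical in step 10.

Step 10
Reactants: 14 spiro-epoxide at C10–C20; 15 (5S)-5-[(1S,2R,5S)-menthyloxy]furan-2(5H)-one
Product: 16 hydroxy lactone acetal (C9–C10 coupling product)
Conditions: (C5H5)2TiCl2 (2.2 equiv), Zn dust, THF, rt; aq. NH4Cl work-up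
Reagents that add atoms: none
Why: Nugent–RajanBabu opening of the epoxide by (C5H5)2TiCl (trivalent titanium) gives the tertiary C10 radical, whose Giese addition to the butenolide should occur anti to the menthyloxy group (sets C9) and on the ring-A face opposite the cis C1 and C5 substituents (sets C10), the adduct radical being reduced to the titanium enolate and protonated on work-up.

Step 11
Reactants: 16 hydroxy lactone acetal (C9–C10 coupling product)
Product: 17 spiro delta-lactone aldehyde (C11 = CHO on C9)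
Conditions: LiN(SiMe3)2 (1.05 equiv), THF, −78 to −30 °C; AcOH
Reagents that add atoms: none
Why: translactonisation in which the C20 alkoxide attacks the pseudo-ester carbonyl C7 through a six-membered transition state and the tetrahedral intermediate expels the more stable hemiacetal alkoxide, which on acidic quench releases the C11 aldehyde and menthol without exposing the epimerisable C9 to base.

Step 12
Reactants: 17 spiro delta-lactone aldehyde (C11 = CHO on C9); 18 2,3-dichloroprop-1-ene
Product: 19 (11R)-homoallylic alcohol carrying the 2-chloroallyl arm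
Conditions: In powder, NaI, DMF, rt
Reagents that add atoms: none
Why: Barbier-type indium-mediated 2-chloroallylation (allylic chloride activated by iodide exchange) is chemoselective for the aldehyde over the lactone, and although Felkin–Anh attack anti to C10 should favour the (11R) alcohol drawn, both C11 epimers converge in step 13.

Step 13
Reactants: 19 (11R)-homoallylic alcohol carrying the 2-chloroallyl arm
Product: 20 C11 ketone
Conditions: 1,1,1-triacetoxy-1,1-dihydro-1,2-benziodoxol-3(1H)-one (DMP), CH2Cl2, rt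
Reagents that add atoms: none
Why: neutral Dess–Martin oxidation gives the C11 ketone without epimerising C9 or moving the chloroalkene into conjugation.

Step 14
Reactants: 20 C11 ketone
Product: 22 (11S)-tert-butyldimethylsilyl ether, via lithium alkoxide 21 (not isolated)
Conditions: Li[HB(s-Bu)3], THF, −78 °C; then t-BuMe2SiOSO2CF3, 2,6-lutidine, −78 to −20 °C
Reagents that add atoms: tert-butyldimethylsilyl trifluoromethanesulfonate, CC(C)(C)[Si](C)(C)OS(=O)(=O)C(F)(F)F
Why: Felkin–Anh reduction in which the bulky hydride attacks anti to quaternary C10 should give the (11S) carbinol (the epimer of the Barbier product, since hydrogen instead of carbon is delivered), and in situ silylation caps the alkoxide before it can translactonise onto C7.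

Step 15
Reactants: 22 (11S)-tert-butyldimethylsilyl ether
Product: 23 8-phenylselanyl lactone
Conditions: LiN(i-Pr)2, THF, −78 °C; PhSeCl
Reagents that add atoms: benzeneselenenyl chloride, Cl[Se]c1ccccc1
Why: selenenylation of the lactone enolate at C8 (anti to the C9 substituent, configuration irrelevant) installs the radical leaving group and acidifies C8–H for the next alkylation.

Step 16
Reactants: 23 8-phenylselanyl lactone; 24 propargyl bromide
Product: 25 8-phenylselanyl-8-propargyl lactone
Conditions: LiN(i-Pr)2, THF/DMPU, −78 to −30 °C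
Reagents that add atoms: none
Why: alkylation of the selenium-stabilised lactone enolate with the reactive propargylic bromide builds quaternary C8 carrying both the C15–C17 unit and the radical precursor (the weakly basic enolate should leave the alkyne C–H alone; C8 configuration is irrelevant).

Step 17
Reactants: 25 8-phenylselanyl-8-propargyl lactone
Product: 27 tetracyclic ent-kaur-16-ene core, via bridgehead chloride 26 (not isolated)
Conditions: Bu3SnH (1.3 equiv, syringe pump), azobisisobutyronitrile, toluene (5 mM), 90 °C; then Bu3SnH (3 equiv), 1,1'-azobis(cyclohexanecarbonitrile), 110 °C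
Reagents that add atoms: none
Why: The tributyltin radical abstracts the phenylselanyl group to give the tertiary C8 radical alpha to the lactone carbonyl, which adds to C14 and then, as the alpha-chloro C13 radical, to C16 of the propargyl group; the C17 vinyl radical takes hydrogen from the stannane and the bridgehead chloride 26 is reduced by the same chain at the higher temperature. The closest known reaction type is the tin-hydride tandem cyclisation of an alpha-carbonyl radical onto an alkene and then an alkyne, used to build methylene-bicyclo[3.2.1]octanes. Ring C closes 6-endo-trig and ring D 5-exo-dig. C8 is set by attack of C14 on the lactone face that carries the C11 arm, which A(1,2) strain with the propargyl group and the anti relationship to C5 hold pseudo-axial, giving the cis lactone/ring C junction; C13 is then fixed by the bicycle, since C16 can reach the radical only from the face of the axial C15 arm. The step needs 6-endo over 5-exo regioselectivity, secured by the chlorine on C13 (attack at the unsubstituted terminus gives a stabilised tertiary radical and avoids a bond between two fully substituted carbons). It also needs cyclisation to outrun hydrogen transfer, secured by slow stannane addition at high dilution.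

Step 18
Reactants: 27 tetracyclic ent-kaur-16-ene core
Product: 28 C1 alcohol
Conditions: DDQ, CH2Cl2/pH 7 buffer, 0 °C to rt
Reagents that add atoms: none
Why: oxidative cleavage of the electron-rich 4-methoxybenzyl ether frees the C1 hydroxyl while the silyl ethers, the lactone and the exocyclic alkene should be untouched.

Step 19
Reactants: 28 C1 alcohol
Product: 29 C1 acetate
Conditions: Ac2O, pyridine, 4-(dimethylamino)pyridine (cat.), CH2Cl2, rt
Reagents that add atoms: acetic anhydride, CC(=O)OC(C)=O
Why: acylation of the only free hydroxyl installs the C1 acetate of the target now that no strongly basic step remains.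

Step 20
Reactants: 29 C1 acetate
Product: 31 15-oxo-16-ene, via allylic alcohol 30 (not isolated)
Conditions: SeO2 (0.5 equiv), t-BuOOH, CH2Cl2, rt; then DMP, rt
Reagents that add atoms: selenium dioxide, O=[Se]=O; tert-butyl hydroperoxide, CC(C)(C)OO
Why: the ene reaction and [2,3]-sigmatropic shift of the allylseleninic acid oxygenate C15, the only allylic position that can react (C13 is a bridgehead), from the open exo face, and Dess–Martin oxidation then gives the enone so that the C15 configuration can be set by hydride delivery.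

Step 21
Reactants: 31 15-oxo-16-ene
Product: 32 15-alcohol (bis-silyl ether of the target)
Conditions: NaBH4, CeCl3·7H2O, MeOH, −78 °C
Reagents that add atoms: none
Why: Luche 1,2-reduction should deliver hydride to the exo face of the ring-D ketone, the endo face being shielded by ring C and the axial C11 silyloxy group, which places the C15 hydroxyl on the side of the C9–C11–C12 bridge as required.

Step 22
Reactants: 32 15-alcohol (bis-silyl ether of the target)
Product: 33 target CNP0210922.1
Conditions: HF·pyridine, pyridine, THF, 0 °C to rt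
Reagents that add atoms: none
Why: buffered fluoride should cleave the secondary tert-butyldimethylsilyl and primary tert-butyldiphenylsilyl ethers together and leave the acetate, the lactone and the allylic alcohol intact.

Compound list

1 | 4,4-dimethylcyclohexa-2,5-dien-1-one | O=C1C=CC(C)(C)C=C1 | starting material
2 | potassium vinyltrifluoroborate | C=C[B-](F)(F)F.[K+] | starting material
3 | (R)-5-ethenyl-4,4-dimethylcyclohex-2-en-1-one | O=C1C=CC(C)(C)[C@@H](C=C)C1 | intermediate
4 | (S)-2,2-dimethyl-5-oxocyclohex-3-ene-1-carbaldehyde (keto aldehyde) | O=C1C=CC(C)(C)[C@@H](C=O)C1 | intermediate (not isolated)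
5 | (S)-5-(hydroxymethyl)-4,4-dimethylcyclohex-2-en-1-one | O=C1C=CC(C)(C)[C@@H](CO)C1 | intermediate
6 | (S)-5-[(tert-butyldiphenylsilyloxy)methyl]-4,4-dimethylcyclohex-2-en-1-one | O=C1C=CC(C)(C)[C@@H](CO[Si](c2ccccc2)(c2ccccc2)C(C)(C)C)C1 | intermediate
7 | N,N-dimethylmethyleneiminium iodide | C=[N+](C)C.[I-] | starting material
8 | (5S,6R)-6-[(dimethylamino)methyl]-5-[(tert-butyldiphenylsilyloxy)methyl]-4,4-dimethylcyclohex-2-en-1-one | O=C1C=CC(C)(C)[C@@H](CO[Si](c2ccccc2)(c2ccccc2)C(C)(C)C)[C@@H]1CN(C)C | intermediate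
9 | (2R,3S)-2-[(dimethylamino)methyl]-3-[(tert-butyldiphenylsilyloxy)methyl]-4,4-dimethylcyclohexan-1-one | O=C1CCC(C)(C)[C@@H](CO[Si](c2ccccc2)(c2ccccc2)C(C)(C)C)[C@@H]1CN(C)C | intermediate
10 | trimethylammonium iodide (methiodide) of 9 | O=C1CCC(C)(C)[C@@H](CO[Si](c2ccccc2)(c2ccccc2)C(C)(C)C)[C@@H]1C[N+](C)(C)C.[I-] | intermediate (not isolated)
11 | (R)-3-[(tert-butyldiphenylsilyloxy)methyl]-4,4-dimethyl-2-methylidenecyclohexan-1-one | C=C1C(=O)CCC(C)(C)[C@H]1CO[Si](c2ccccc2)(c2ccccc2)C(C)(C)C | intermediate
12 | (1S,3R)-3-[(tert-butyldiphenylsilyloxy)methyl]-4,4-dimethyl-2-methylidenecyclohexan-1-ol (OH and CH2OSi cis) | C=C1[C@@H](O)CCC(C)(C)[C@H]1CO[Si](c2ccccc2)(c2ccccc2)C(C)(C)C | intermediate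
13 | 4-methoxybenzyl ether of 12 | C=C1[C@@H](OCc2ccc(OC)cc2)CCC(C)(C)[C@H]1CO[Si](c2ccccc2)(c2ccccc2)C(C)(C)C | intermediate
14 | spiro-epoxide of 13 at C10–C20 (epoxide oxygen anti to the C1 and C5 substituents; either C10 epimer serves) | C1O[C@@]12[C@@H](OCc3ccc(OC)cc3)CCC(C)(C)[C@H]2CO[Si](c3ccccc3)(c3ccccc3)C(C)(C)C | intermediate
15 | (5S)-5-{[(1S,2R,5S)-5-methyl-2-(propan-2-yl)cyclohexyl]oxy}furan-2(5H)-one | O=C1C=C[C@@H](O[C@H]2C[C@@H](C)CC[C@@H]2C(C)C)O1 | starting material
16 | hydroxy lactone acetal: 5-(d-menthyloxy)-gamma-butyrolactone carrying at C9 (trans to the menthyloxy group) the quaternary C10 of ring A, which also bears C20H2OH; 1-O-PMB, 6-O-TBDPS | OC[C@@]1([C@H]2CC(=O)O[C@@H]2O[C@H]3C[C@@H](C)CC[C@@H]3C(C)C)[C@@H](OCc4ccc(OC)cc4)CCC(C)(C)[C@H]1CO[Si](c5ccccc5)(c5ccccc5)C(C)(C)C | intermediate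
17 | spiro delta-lactone aldehyde (7,20-olide; C9 bears CHO = C11); 1-O-PMB, 6-O-TBDPS | O=C[C@@H]1CC(=O)OC[C@]12[C@@H](OCc3ccc(OC)cc3)CCC(C)(C)[C@H]2CO[Si](c3ccccc3)(c3ccccc3)C(C)(C)C | intermediate
18 | 2,3-dichloroprop-1-ene | C=C(Cl)CCl | starting material
19 | (11R)-homoallylic alcohol: C11 carbinol carrying the 2-chloroallyl arm (C12–C14) | C=C(Cl)C[C@@H](O)[C@@H]1CC(=O)OC[C@]12[C@@H](OCc3ccc(OC)cc3)CCC(C)(C)[C@H]2CO[Si](c3ccccc3)(c3ccccc3)C(C)(C)C | intermediate
20 | C11 ketone | C=C(Cl)CC(=O)[C@@H]1CC(=O)OC[C@]12[C@@H](OCc3ccc(OC)cc3)CCC(C)(C)[C@H]2CO[Si](c3ccccc3)(c3ccccc3)C(C)(C)C | intermediate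
21 | lithium (11S)-alkoxide | C=C(Cl)C[C@H]([O-])[C@@H]1CC(=O)OC[C@]12[C@@H](OCc3ccc(OC)cc3)CCC(C)(C)[C@H]2CO[Si](c3ccccc3)(c3ccccc3)C(C)(C)C.[Li+] | intermediate (not isolated)
22 | (11S)-11-O-TBS ether | C=C(Cl)C[C@H](O[Si](C)(C)C(C)(C)C)[C@@H]1CC(=O)OC[C@]12[C@@H](OCc3ccc(OC)cc3)CCC(C)(C)[C@H]2CO[Si](c3ccccc3)(c3ccccc3)C(C)(C)C | intermediate
23 | 8-phenylselanyl lactone (selenium trans to the C11 arm) | C=C(Cl)C[C@H](O[Si](C)(C)C(C)(C)C)[C@@H]1[C@@H]([Se]c4ccccc4)C(=O)OC[C@]12[C@@H](OCc3ccc(OC)cc3)CCC(C)(C)[C@H]2CO[Si](c3ccccc3)(c3ccccc3)C(C)(C)C | intermediate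
24 | propargyl bromide (3-bromoprop-1-yne) | C#CCBr | starting material
25 | 8-phenylselanyl-8-propargyl lactone (propargyl trans to the C11 arm) | C=C(Cl)C[C@H](O[Si](C)(C)C(C)(C)C)[C@@H]1[C@](CC#C)([Se]c4ccccc4)C(=O)OC[C@]12[C@@H](OCc3ccc(OC)cc3)CCC(C)(C)[C@H]2CO[Si](c3ccccc3)(c3ccccc3)C(C)(C)C | intermediate
26 | 13-chloro tetracycle (bridgehead chloride) | C=C1[C@]2(Cl)C[C@H](O[Si](C)(C)C(C)(C)C)[C@@H]3[C@](C2)(C(=O)OC[C@]34[C@@H](OCc5ccc(OC)cc5)CCC(C)(C)[C@H]4CO[Si](c5ccccc5)(c5ccccc5)C(C)(C)C)C1 | intermediate (not isolated)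
27 | tetracyclic 6,7-seco-ent-kaur-16-en-7,20-olide core; 1-O-PMB, 6-O-TBDPS, 11-O-TBS, C15 = CH2 | C=C1[C@@H]2C[C@H](O[Si](C)(C)C(C)(C)C)[C@@H]3[C@](C2)(C(=O)OC[C@]34[C@@H](OCc5ccc(OC)cc5)CCC(C)(C)[C@H]4CO[Si](c5ccccc5)(c5ccccc5)C(C)(C)C)C1 | intermediate
28 | C1 alcohol | C=C1[C@@H]2C[C@H](O[Si](C)(C)C(C)(C)C)[C@@H]3[C@](C2)(C(=O)OC[C@]34[C@@H](O)CCC(C)(C)[C@H]4CO[Si](c5ccccc5)(c5ccccc5)C(C)(C)C)C1 | intermediate
29 | C1 acetate | C=C1[C@@H]2C[C@H](O[Si](C)(C)C(C)(C)C)[C@@H]3[C@](C2)(C(=O)OC[C@]34[C@@H](OC(C)=O)CCC(C)(C)[C@H]4CO[Si](c5ccccc5)(c5ccccc5)C(C)(C)C)C1 | intermediate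
30 | 15-epi allylic alcohol (C15 hydroxyl exo, pointing away from ring C) | C=C1[C@@H]2C[C@H](O[Si](C)(C)C(C)(C)C)[C@@H]3[C@](C2)(C(=O)OC[C@]34[C@@H](OC(C)=O)CCC(C)(C)[C@H]4CO[Si](c5ccccc5)(c5ccccc5)C(C)(C)C)[C@H]1O | intermediate (not isolated)
31 | 15-oxo-16-ene | C=C1[C@@H]2C[C@H](O[Si](C)(C)C(C)(C)C)[C@@H]3[C@](C2)(C(=O)OC[C@]34[C@@H](OC(C)=O)CCC(C)(C)[C@H]4CO[Si](c5ccccc5)(c5ccccc5)C(C)(C)C)C1=O | intermediate
32 | 15-alcohol with the target configuration; 6-O-TBDPS, 11-O-TBS | C=C1[C@@H]2C[C@H](O[Si](C)(C)C(C)(C)C)[C@@H]3[C@](C2)(C(=O)OC[C@]34[C@@H](OC(C)=O)CCC(C)(C)[C@H]4CO[Si](c5ccccc5)(c5ccccc5)C(C)(C)C)[C@@H]1O | intermediate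
33 | CNP0210922.1 | C=C1[C@@H]2C[C@H](O)[C@@H]3[C@](C2)(C(=O)OC[C@]32[C@@H](OC(C)=O)CCC(C)(C)[C@H]2CO)[C@@H]1O | target

Total step count: 22. Longest linear sequence: 22 steps (1 to 33); 2, 7, 15, 18 and 24 enter as purchased building blocks.

Steps most likely to fail

1. Step 17 (key step). What may go wrong: hydrogen transfer from the stannane to the C8 or C13 radical before ring closure, or closure of ring C to the trans-fused junction. Fallback, setting out from 23 and coming back at 27: the two bonds are made in separate operations and C8 is fixed by a polar step. Irradiation of 23 with catalytic hexabutylditin in benzene should effect a phenylselanyl group-transfer 6-endo cyclisation to the cis-fused lactone/ring-C bicycle with chlorine and phenylselanyl on C13 F1. LiN(i-Pr)2 and propargyl bromide then alkylate C8 from the convex face to give the quaternary propargyl lactone F2. Bu3SnH with azobisisobutyronitrile abstracts the phenylselanyl group, the alpha-chloro C13 radical closes 5-exo-dig to 26, and the chloride is reduced on to 27.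

2. Step 10. What may go wrong: addition of the hindered tertiary radical to the beta-substituted butenolide is too slow, so that reduction of the radical by the titanium reagent and elimination to an allylic alcohol win. Fallback, setting out from 14 and coming back at 17: the same radical is trapped by unhindered 2,2,2-trifluoroethyl acrylate under the same titanocene conditions, giving after lactonisation the saturated spirolactone F3. Selenenylation (LiN(i-Pr)2, PhSeBr) gives the alpha-phenylselanyl lactone F4, and H2O2 gives the 8,9-unsaturated lactone F5 by selenoxide elimination. Conjugate addition of a vinyl cuprate (vinylmagnesium bromide, CuI, Me3SiCl), expected anti to the bulkier C5 branch of ring A, gives the 9-vinyl lactone F6, and ozonolysis (O3; PPh3) gives 17.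

3. Step 16. What may go wrong: C-alkylation at the crowded selenium-bearing carbon gives way to O-alkylation or to proton transfer from the alkyne. Fallback, setting out from 22 and coming back at 27: the order is reversed so that the quaternary centre is made by selenenylation with a small electrophile. Alkylation of the enolate of 22 with 3-bromo-1-(trimethylsilyl)prop-1-yne gives the silylpropargyl lactone F7. LiN(i-Pr)2 and PhSeBr give the quaternary selenide F8. Protodesilylation with catalytic AgNO3 and 2,6-lutidine in aqueous acetone gives the terminal alkyne F9, the C8 epimer of 25, which enters step 17 unchanged because C8 becomes planar there.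

Further compounds

F1 | step 17 | cis-fused lactone/ring-C bicycle with Cl and SePh on C13 and H on C8 (epimers at C13) | ClC1([Se]c2ccccc2)C[C@H](O[Si](C)(C)C(C)(C)C)[C@@H]3[C@H](C1)C(=O)OC[C@]34[C@@H](OCc5ccc(OC)cc5)CCC(C)(C)[C@H]4CO[Si](c5ccccc5)(c5ccccc5)C(C)(C)C
F2 | step 17 | C8-propargyl derivative of F1 (propargyl trans to C11 on the lactone ring) | ClC1([Se]c2ccccc2)C[C@H](O[Si](C)(C)C(C)(C)C)[C@@H]3[C@@](C1)(CC#C)C(=O)OC[C@]34[C@@H](OCc5ccc(OC)cc5)CCC(C)(C)[C@H]4CO[Si](c5ccccc5)(c5ccccc5)C(C)(C)C
F3 | step 10 | saturated spiro delta-lactone (C8H2, C9H2); 1-O-PMB, 6-O-TBDPS | C1CC(=O)OC[C@]12[C@@H](OCc3ccc(OC)cc3)CCC(C)(C)[C@H]2CO[Si](c3ccccc3)(c3ccccc3)C(C)(C)C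
F4 | step 10 | 8-phenylselanyl derivative of F3 (epimers at C8) | C1C([Se]c4ccccc4)C(=O)OC[C@]12[C@@H](OCc3ccc(OC)cc3)CCC(C)(C)[C@H]2CO[Si](c3ccccc3)(c3ccccc3)C(C)(C)C
F5 | step 10 | 8,9-unsaturated spiro delta-lactone | C1=CC(=O)OC[C@]12[C@@H](OCc3ccc(OC)cc3)CCC(C)(C)[C@H]2CO[Si](c3ccccc3)(c3ccccc3)C(C)(C)C
F6 | step 10 | 9-vinyl spiro delta-lactone (vinyl on the lactone face of C1) | C=C[C@@H]1CC(=O)OC[C@]12[C@@H](OCc3ccc(OC)cc3)CCC(C)(C)[C@H]2CO[Si](c3ccccc3)(c3ccccc3)C(C)(C)C
F7 | step 16 | 8-[3-(trimethylsilyl)prop-2-ynyl] lactone (trans to the C11 arm) | C=C(Cl)C[C@H](O[Si](C)(C)C(C)(C)C)[C@@H]1[C@@H](CC#C[Si](C)(C)C)C(=O)OC[C@]12[C@@H](OCc3ccc(OC)cc3)CCC(C)(C)[C@H]2CO[Si](c3ccccc3)(c3ccccc3)C(C)(C)C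
F8 | step 16 | 8-phenylselanyl-8-[3-(trimethylsilyl)prop-2-ynyl] lactone (selenium trans to the C11 arm) | C=C(Cl)C[C@H](O[Si](C)(C)C(C)(C)C)[C@@H]1[C@@](CC#C[Si](C)(C)C)([Se]c4ccccc4)C(=O)OC[C@]12[C@@H](OCc3ccc(OC)cc3)CCC(C)(C)[C@H]2CO[Si](c3ccccc3)(c3ccccc3)C(C)(C)C
F9 | step 16 | C8 epimer of 25 | C=C(Cl)C[C@H](O[Si](C)(C)C(C)(C)C)[C@@H]1[C@@](CC#C)([Se]c4ccccc4)C(=O)OC[C@]12[C@@H](OCc3ccc(OC)cc3)CCC(C)(C)[C@H]2CO[Si](c3ccccc3)(c3ccccc3)C(C)(C)C
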